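Assumption: decalin compounds are named with eremophilane numbering (C-5 = angular-methyl carbon, C-10 = ring-fusion CH, C-8 = ring-B carbonyl, C-15/C-14 = methyls on C-4/C-5, C-11 to C-13 = side chain on C-7; β = face of the C-5 methyl; "trinor" = lacking C-11 to C-13); the SMILES is authoritative.

**Retrosynthetic overview** (disconnections listed in the forward order of bond formation)
1. Acyl chain: hept-1-yne 1 → iodide 3 → enyne 4 (C-5'–C-6', Negishi) → dienyl iodide 6 (5'-Me and 4E, carboalumination), then Heck with acrylic acid 7 (C-3'–C-4') → acid 8.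
2. Ring B is formed first: 2-methylcyclopentane-1,3-dione 9 + but-3-en-2-one 10 → Hajos–Parrish ketone 13 (sets C-5).
3. Ring A is formed second by the key step: vinyl carbinol 15 → one-carbon ring expansion (semipinacol 1,2-shift of the quaternary carbon) → dione 16, which installs C-4 with its methyl.
4. C-3 and C-10: 16 → 17 → 18 (axial 3β-ol, cis ring fusion); the C-3–O ester bond is made by Mitsunobu inversion with 8 → 19.
5. Ring-B oxidation last: C-9 OH (19 → 22), then C-7=C-11 with the C-12 OH from chloroacetone 23 → target 26.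

**Route**

Step 1
Reactants: 1 hept-1-yne
Product: 3 (E)-1-iodohept-1-ene, via alkenylzirconocene 2 (not isolated)
Conditions: Cp2Zr(H)Cl (1.1 equiv), CH2Cl2, rt; then I2, 0 °C
Reagents that add atoms: iodine, II
Why: Schwartz hydrozirconation is a syn, anti-Markovnikov addition and iodinolysis of the C–Zr bond goes with retention, so only the E iodide forms.

Step 2
Reactants: 3 (E)-1-iodohept-1-ene
Product: 4 (E)-non-3-en-1-yne
Conditions: HC≡CMgBr, ZnBr2, THF, 0 °C; then 3, Pd(PPh3)4 (3 mol %), rt
Reagents that add atoms: ethynylmagnesium bromide, C#C[Mg]Br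
Why: Negishi cross-coupling of ethynylzinc bromide with the alkenyl iodide gives the terminal enyne directly with retention of the E geometry.

Step 3
Reactants: 4 (E)-non-3-en-1-yne
Product: 6 (1E,3E)-1-iodo-2-methylnona-1,3-diene, via dienylalane 5 (not isolated)
Conditions: Me3Al (2 equiv), Cp2ZrCl2 (20 mol %), CH2Cl2, rt; then I2, THF, −30 °C
Reagents that add atoms: trimethylaluminium, C[Al](C)C; iodine, II
Why: Negishi zirconium-catalysed carboalumination adds Me–Al syn across the terminal alkyne (methyl on the internal carbon) and iodinolysis with retention fixes the future 4E trisubstituted alkene.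

Step 4
Reactants: 6 (1E,3E)-1-iodo-2-methylnona-1,3-diene; 7 acrylic acid
Product: 8 (2E,4E,6E)-5-methyldodeca-2,4,6-trienoic acid
Conditions: Pd(OAc)2 (5 mol %), K2CO3, n-Bu4NCl, DMF, 40 °C; then aq. HCl
Reagents that add atoms: none
Why: Heck reaction under Jeffery conditions (syn insertion, syn β-hydride elimination) gives the 2E acid and leaves the two existing alkene geometries untouched.

Step 5
Reactants: 9 2-methylcyclopentane-1,3-dione; 10 but-3-en-2-one
Product: 13 (S)-7a-methyl-2,3,7,7a-tetrahydro-1H-indene-1,5(6H)-dione (Hajos–Parrish ketone), via triketone 11 (not isolated), via Hajos ketol 12 (not isolated)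
Conditions: H2O, AcOH (cat.), 75 °C; then (S)-proline (3 mol %), DMF, 20 °C; then H2SO4 (cat.), 95 °C; recrystallise
Reagents that add atoms: none
Why: Michael addition followed by the Hajos–Parrish proline-enamine aldol desymmetrises the two ring carbonyls and sets the quaternary centre as S (future C-5), and acid dehydration gives the enone (ring B).

Step 6
Reactants: 13 (S)-Hajos–Parrish ketone
Product: 15 (1R,7aS)-1-ethenyl-1-hydroxy-7a-methyl-1,2,3,6,7,7a-hexahydro-5H-inden-5-one, via dienamine 14 (not isolated)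
Conditions: pyrrolidine (1.2 equiv), MeOH, 50 °C, evaporate; then CH2=CHMgBr (2.2 equiv), LaCl3·2LiCl (30 mol %), THF, −40 → 0 °C; then aq. AcOH/NaOAc, rt
Reagents that add atoms: vinylmagnesium bromide, C=C[Mg]Br; water, O
Why: The enone is masked in situ as its pyrrolidine dienamine (the steroid 3-enamine tactic for 17-ketone alkylation), so the Grignard 1,2-addition occurs only at the cyclopentanone and from the α face opposite the angular methyl, setting C-1 as R (β-OH).

Step 7
Reactants: 15 (1R,7aS)-1-ethenyl-1-hydroxy-7a-methyl-1,2,3,6,7,7a-hexahydro-5H-inden-5-one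
Product: 16 (4aR,5R)-4a,5-dimethyl-4,4a,7,8-tetrahydronaphthalene-2,6(3H,5H)-dione (4β,5β-dimethyl-11,12,13-trinoreremophil-9-ene-3,8-dione)
Conditions: (salen)Co catalyst (5 mol %), N-fluoro-2,4,6-trimethylpyridinium BF4 (1.5 equiv), PhSiH3 (1.2 equiv), acetone, 0 °C
Reagents that add atoms: none
Why: Cobalt-hydride HAT-initiated radical–polar crossover semipinacol rearrangement: Markovnikov H-atom transfer to the vinyl group and oxidation give a C-4 cation equivalent to which the electron-rich quaternary carbon migrates with retention (1,2-shift, ring expansion to the cyclohexanone), and the rotamer with the new methyl syn to the C–O bond and away from ring B is predicted to place it cis to the angular methyl (4β).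

Step 8
Reactants: 16 (4aR,5R)-4a,5-dimethyl-4,4a,7,8-tetrahydronaphthalene-2,6(3H,5H)-dione
Product: 17 3β-hydroxy-11,12,13-trinoreremophil-9-en-8-one
Conditions: L-Selectride (1.05 equiv), THF, −78 °C; then H2O
Reagents that add atoms: none
Why: L-Selectride attacks the saturated C-3 ketone from the equatorial α side (axial approach is blocked by the syn-axial C-5 methyl) to give the axial 3β-alcohol and leaves the β,β-disubstituted enone intact (chemoselective bulky-hydride reduction).

Step 9
Reactants: 17 3β-hydroxy-11,12,13-trinoreremophil-9-en-8-one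
Product: 18 3β-hydroxy-11,12,13-trinor-10βH-eremophilan-8-one
Conditions: H2 (1 atm), 10% Pd/C, EtOAc, rt
Reagents that add atoms: none
Why: Heterogeneous catalytic hydrogenation of 4,5-dimethyl octalones of this type adds hydrogen to C-10 from the β face and gives the cis-fused decalone, as in the fukinone series.

Step 10
Reactants: 18 3β-hydroxy-11,12,13-trinor-10βH-eremophilan-8-one; 8 (2E,4E,6E)-5-methyldodeca-2,4,6-trienoic acid
Product: 19 8-oxo-11,12,13-trinor-10βH-eremophilan-3α-yl (2E,4E,6E)-5-methyldodeca-2,4,6-trienoate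
Conditions: PPh3, DIAD, PhMe, 0 °C → rt
Reagents that add atoms: none
Why: Mitsunobu esterification: the carboxylate of 8 displaces the axial 3β-oxyphosphonium by SN2 with inversion, giving the equatorial 3α-ester at the only free hydroxyl in the molecule.

Step 11
Reactants: 19 8-oxo-11,12,13-trinor-10βH-eremophilan-3α-yl (2E,4E,6E)-5-methyldodeca-2,4,6-trienoate
Product: 22 9β-hydroxy-8-oxo-11,12,13-trinor-10βH-eremophilan-3α-yl (2E,4E,6E)-5-methyldodeca-2,4,6-trienoate, via silyl enol ether 20 (not isolated), via silyloxy epoxide 21 (not isolated)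
Conditions: TMSCl, NaI, Et3N, MeCN, rt; then DMDO (1.0 equiv), acetone, −40 °C; then aq. citric acid, THF
Reagents that add atoms: dimethyldioxirane, CC1(C)OO1
Why: Under equilibrating silylation a cis-fused 2-decalone with the angular methyl on the far bridgehead enolises toward the ring fusion (C-9, as 5β-3-keto steroids give Δ3 enol derivatives), and Rubottom oxidation with DMDO from the convex β face, much faster on the silyl enol ether than on the ester-conjugated triene, gives the equatorial 9β-hydroxy ketone.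

Step 12
Reactants: 22 9β-hydroxy-8-oxo-11,12,13-trinor-10βH-eremophilan-3α-yl (2E,4E,6E)-5-methyldodeca-2,4,6-trienoate; 23 chloroacetone
Product: 26 (7(11)Z)-9β,12-dihydroxy-8-oxo-10βH-eremophil-7(11)-en-3α-yl (2E,4E,6E)-5-methyldodeca-2,4,6-trienoate (target), via chlorohydrin aldolate 24 (not isolated), via epoxy ketone 25 (not isolated)
Conditions: LiHMDS (2.1 equiv), THF, −78 °C; then 23, −78 → −20 °C; then LiHMDS (1.1 equiv), −78 → 0 °C; pH 7 buffer
Reagents that add atoms: none
Why: Proposed new method: a one-pot lithium-templated aldol/epoxide-closure/E1cB cascade in which the C-7 lithium enolate (the only CH2 α to C-8, C-9 being an alkoxide) adds to the activated carbonyl of chloroacetone, the aldolate displaces chloride to give the 2-methyloxiranyl ketone 25, and re-enolisation opens the epoxide by E1cB only through the rotamer in which the enolate-bound lithium reaches the oxirane oxygen, so that CH2O– ends cis to the carbonyl and the Z tetrasubstituted C-7=C-11 alkene with free C-12 OH forms without protecting groups; the closest known reaction types are the aldol/ring-closure half of the (interrupted) Feist–Benary reaction of α-halo ketones and the base-mediated isomerisation of β,γ-epoxy ketones to γ-hydroxy enones.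

**Compound list**
1 | hept-1-yne | CCCCCC#C | starting material
2 | chloridobis(cyclopentadienyl)[(E)-hept-1-enyl]zirconium | CCCCC/C=C/[Zr](Cl)(C1C=CC=C1)C1C=CC=C1 | intermediate
3 | (E)-1-iodohept-1-ene | CCCCC/C=C/I | intermediate
4 | (E)-non-3-en-1-yne | CCCCC/C=C/C#C | intermediate
5 | dimethyl[(1E,3E)-2-methylnona-1,3-dien-1-yl]alumane | CCCCC/C=C/C(C)=C/[Al](C)C | intermediate
6 | (1E,3E)-1-iodo-2-methylnona-1,3-diene | CCCCC/C=C/C(C)=C/I | intermediate
7 | acrylic acid (prop-2-enoic acid) | C=CC(=O)O | starting material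
8 | (2E,4E,6E)-5-methyldodeca-2,4,6-trienoic acid | CCCCC/C=C/C(C)=C/C=C/C(=O)O | intermediate
9 | 2-methylcyclopentane-1,3-dione | CC1C(=O)CCC1=O | starting material
10 | but-3-en-2-one | CC(=O)C=C | starting material
11 | 2-methyl-2-(3-oxobutyl)cyclopentane-1,3-dione | CC(=O)CCC1(C)C(=O)CCC1=O | intermediate
12 | (3aS,7aS)-3a-hydroxy-7a-methylhexahydro-1H-indene-1,5(4H)-dione | C[C@]12CCC(=O)C[C@@]1(O)CCC2=O | intermediate
13 | (S)-7a-methyl-2,3,7,7a-tetrahydro-1H-indene-1,5(6H)-dione (Hajos–Parrish ketone) | C[C@]12CCC(=O)C=C1CCC2=O | intermediate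
14 | (S)-7a-methyl-5-(pyrrolidin-1-yl)-2,6,7,7a-tetrahydro-1H-inden-1-one | C[C@]12CCC(N3CCCC3)=CC1=CCC2=O | intermediate
15 | (1R,7aS)-1-ethenyl-1-hydroxy-7a-methyl-1,2,3,6,7,7a-hexahydro-5H-inden-5-one (OH cis to the angular methyl) | C=C[C@]1(O)CCC2=CC(=O)CC[C@]12C | intermediate
16 | (4aR,5R)-4a,5-dimethyl-4,4a,7,8-tetrahydronaphthalene-2,6(3H,5H)-dione (4β,5β-dimethyl-11,12,13-trinoreremophil-9-ene-3,8-dione) | O=C1CCC2=CC(=O)CC[C@]2(C)[C@H]1C | intermediate
17 | 3β-hydroxy-11,12,13-trinoreremophil-9-en-8-one (OH cis to both methyls) | O[C@H]1CCC2=CC(=O)CC[C@]2(C)[C@H]1C | intermediate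
18 | 3β-hydroxy-11,12,13-trinor-10βH-eremophilan-8-one (cis-decalin; 3-OH, 4-Me, 5-Me and 10-H all β) | O[C@H]1CC[C@@H]2CC(=O)CC[C@]2(C)[C@H]1C | intermediate
19 | 8-oxo-11,12,13-trinor-10βH-eremophilan-3α-yl (2E,4E,6E)-5-methyldodeca-2,4,6-trienoate | CCCCC/C=C/C(C)=C/C=C/C(=O)O[C@@H]1CC[C@@H]2CC(=O)CC[C@]2(C)[C@H]1C | intermediate
20 | 8-(trimethylsilyloxy)-11,12,13-trinor-10βH-eremophil-8-en-3α-yl (2E,4E,6E)-5-methyldodeca-2,4,6-trienoate | CCCCC/C=C/C(C)=C/C=C/C(=O)O[C@@H]1CC[C@@H]2C=C(O[Si](C)(C)C)CC[C@]2(C)[C@H]1C | intermediate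
21 | 8β,9β-epoxy-8α-(trimethylsilyloxy)-11,12,13-trinor-10βH-eremophilan-3α-yl (2E,4E,6E)-5-methyldodeca-2,4,6-trienoate | CCCCC/C=C/C(C)=C/C=C/C(=O)O[C@@H]1CC[C@@H]2[C@H]3O[C@@]3(O[Si](C)(C)C)CC[C@]2(C)[C@H]1C | intermediate
22 | 9β-hydroxy-8-oxo-11,12,13-trinor-10βH-eremophilan-3α-yl (2E,4E,6E)-5-methyldodeca-2,4,6-trienoate | CCCCC/C=C/C(C)=C/C=C/C(=O)O[C@@H]1CC[C@@H]2[C@@H](O)C(=O)CC[C@]2(C)[C@H]1C | intermediate
23 | chloroacetone (1-chloropropan-2-one) | CC(=O)CCl | starting material
24 | 12-chloro-9β,11-dihydroxy-8-oxo-10βH-eremophilan-3α-yl (2E,4E,6E)-5-methyldodeca-2,4,6-trienoate (lithium alkoxide in the flask; C-7/C-11 mixture) | CCCCC/C=C/C(C)=C/C=C/C(=O)O[C@@H]1CC[C@@H]2[C@@H](O)C(=O)C(C(C)(O)CCl)C[C@]2(C)[C@H]1C | intermediate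
25 | 11,12-epoxy-9β-hydroxy-8-oxo-10βH-eremophilan-3α-yl (2E,4E,6E)-5-methyldodeca-2,4,6-trienoate (C-7/C-11 mixture) | CCCCC/C=C/C(C)=C/C=C/C(=O)O[C@@H]1CC[C@@H]2[C@@H](O)C(=O)C(C3(C)CO3)C[C@]2(C)[C@H]1C | intermediate
26 | (7(11)Z)-9β,12-dihydroxy-8-oxo-10βH-eremophil-7(11)-en-3α-yl (2E,4E,6E)-5-methyldodeca-2,4,6-trienoate (3R,4R,5R,9R,10S) | CCCCC/C=C/C(C)=C/C=C/C(=O)O[C@@H]1CC[C@@H]2[C@@H](O)C(=O)/C(=C(/C)CO)C[C@]2(C)[C@H]1C | target

**Totals**
Total step count: 12 (4 for the acid, 8 for the core including the coupling).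
Longest linear sequence: 8 steps (steps 5 to 12, from 9 and 10 to 26).

**Three steps most likely to fail**

Step 12 (the proposed new cascade). Risks are proton transfer or C-alkylation with chloroacetone, deprotonation of the trienoate by LiHMDS, and formation of the 7(11)E isomer. The fallback uses known chemistry, sets out from 22 and comes back at 26. TESOTf/Et3N (CH2Cl2, −78 °C) silylates the C-9 hydroxyl and enolises toward C-7 to give the bis-silyl compound, 9β-(triethylsilyloxy)-8-(triethylsilyloxy)-trinoreremophil-7-ene ester F4. A Lewis-acid (TiCl4 or BF3·OEt2) Mukaiyama aldol with commercial 1-(tert-butyldimethylsilyloxy)propan-2-one gives the tertiary aldol F5. Dehydration (SOCl2/pyridine, 0 °C, or Burgess reagent) gives the silyl-protected 7(11)-enone as an E/Z mixture F6. HF·pyridine/pyridine removes both silyl groups to give 26 together with its 7(11)E isomer F7. The two are separated, and F7 is recycled by 350 nm E→Z photoisomerisation; the Z isomer should be favoured by its internal O–H···O=C hydrogen bond.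

Step 7 (ring expansion). Risks are epoxide formation instead of the 1,2-shift, migration of C-2 instead of the quaternary carbon, and formation of the 4-epimer. The fallback sets out from 15 and comes back at 16. NBS (CH2Cl2/i-PrOH, 0 °C) generates a bromonium ion on the vinyl group and triggers the same migration ionically (halogen-induced semipinacol ring expansion), giving 15-bromo-11,12,13-trinoreremophil-9-ene-3,8-dione (4β-bromomethyl) F1. Radical debromination (Bu3SnH at high concentration, AIBN, PhH, 80 °C) then gives 16.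

Step 10 (Mitsunobu esterification). Risks are E2 elimination and sluggish displacement at a hindered axial alcohol by a weakly acidic trienoic acid. The fallback sets out from 18 and comes back at 19. Mitsunobu inversion with the more acidic 4-nitrobenzoic acid (PPh3, DIAD, PhMe) gives 8-oxo-11,12,13-trinor-10βH-eremophilan-3α-yl 4-nitrobenzoate F2. Methanolysis (K2CO3, MeOH) frees the equatorial alcohol 3α-hydroxy-11,12,13-trinor-10βH-eremophilan-8-one F3. This is acylated with retention by the Yamaguchi mixed anhydride of 8 (2,4,6-trichlorobenzoyl chloride, Et3N, then DMAP, PhMe) to give 19.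

**Further compounds**
F1 | step 7 | 15-bromo-11,12,13-trinoreremophil-9-ene-3,8-dione (4β-bromomethyl analogue of 16) | O=C1CCC2=CC(=O)CC[C@]2(C)[C@H]1CBr
F2 | step 10 | 8-oxo-11,12,13-trinor-10βH-eremophilan-3α-yl 4-nitrobenzoate | O=C(O[C@@H]1CC[C@@H]2CC(=O)CC[C@]2(C)[C@H]1C)c1ccc(cc1)[N+](=O)[O-]
F3 | step 10 | 3α-hydroxy-11,12,13-trinor-10βH-eremophilan-8-one | O[C@@H]1CC[C@@H]2CC(=O)CC[C@]2(C)[C@H]1C
F4 | step 12 | 8,9β-bis(triethylsilyloxy)-11,12,13-trinor-10βH-eremophil-7-en-3α-yl (2E,4E,6E)-5-methyldodeca-2,4,6-trienoate | CCCCC/C=C/C(C)=C/C=C/C(=O)O[C@@H]1CC[C@@H]2[C@@H](O[Si](CC)(CC)CC)C(O[Si](CC)(CC)CC)=CC[C@]2(C)[C@H]1C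
F5 | step 12 | 12-(tert-butyldimethylsilyloxy)-11-hydroxy-8-oxo-9β-(triethylsilyloxy)-10βH-eremophilan-3α-yl (2E,4E,6E)-5-methyldodeca-2,4,6-trienoate (C-7/C-11 mixture) | CCCCC/C=C/C(C)=C/C=C/C(=O)O[C@@H]1CC[C@@H]2[C@@H](O[Si](CC)(CC)CC)C(=O)C(C(C)(O)CO[Si](C)(C)C(C)(C)C)C[C@]2(C)[C@H]1C
F6 | step 12 | 12-(tert-butyldimethylsilyloxy)-8-oxo-9β-(triethylsilyloxy)-10βH-eremophil-7(11)-en-3α-yl (2E,4E,6E)-5-methyldodeca-2,4,6-trienoate (E/Z mixture) | CCCCC/C=C/C(C)=C/C=C/C(=O)O[C@@H]1CC[C@@H]2[C@@H](O[Si](CC)(CC)CC)C(=O)C(=C(C)CO[Si](C)(C)C(C)(C)C)C[C@]2(C)[C@H]1C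
F7 | step 12 | (7(11)E)-9β,12-dihydroxy-8-oxo-10βH-eremophil-7(11)-en-3α-yl (2E,4E,6E)-5-methyldodeca-2,4,6-trienoate | CCCCC/C=C/C(C)=C/C=C/C(=O)O[C@@H]1CC[C@@H]2[C@@H](O)C(=O)/C(=C(\C)CO)C[C@]2(C)[C@H]1C
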